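The route builds ring B last, from open-chain parts, on a finished chromone (rings A and C). Ring B is a 4-methoxyphenol: the free hydroxyl at C2' lies para to the C5' methoxy, with the chromone at C1' ortho to the hydroxyl and a second methoxy at C4'. A benzannulation of a methoxy(alkenyl)carbene chromium complex with a terminal alkyne and one CO ligand delivers exactly this pattern, so one operation forms C5'–C6', C1'–C2' and C2'–C3' and leaves the lone phenol unprotected. The precursor is 2-ethynyl-3,7,8-trimethoxychromone, made from 1,2,3-trimethoxybenzene by acylation, chromone closure, C2 iodination and alkynylation. Its partner is the α-methoxyvinyl Fischer carbene.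

Key step: step 7

Assumption: flavone numbering is used (rings A and C form the chromone, ring B is the aryl group at C2), and chromium complexes are drawn in SMILES with metal and ligands as dot-separated components.

Step 1
Reactants: 1 1,2,3-trimethoxybenzene; 2 methoxyacetyl chloride
Product: 4 1-(2-hydroxy-3,4-dimethoxyphenyl)-2-methoxyethan-1-one, via 2-methoxy-1-(2,3,4-trimethoxyphenyl)ethan-1-one 3 (not isolated)
Conditions: AlCl3 (2.5 equiv), CH2Cl2, 0 °C → reflux; aqueous HCl
Reagents that add atoms: none
Why: Friedel–Crafts acylation should occur at C4 of 1 (para to one outer methoxy, ortho to the other), after which AlCl3 chelated between the new ketone and the flanking ortho methoxy cleaves only that ether (chelation-directed ortho-demethylation), sparing the aliphatic α-methoxy group and the two other aryl ethers.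

Step 2
Reactants: 4 1-(2-hydroxy-3,4-dimethoxyphenyl)-2-methoxyethan-1-one
Product: 6 3,7,8-trimethoxy-4H-chromen-4-one, via enaminone 5 (not isolated)
Conditions: Me2NCH(OMe)2 (3 equiv), toluene, 100 °C; then AcOH, 80 °C
Reagents that add atoms: N,N-dimethylformamide dimethyl acetal, COC(OC)N(C)C
Why: The activated methylene condenses with the amide acetal to the enaminone, and the ortho phenol then displaces dimethylamine by conjugate addition–elimination to close ring C (enaminone route to 3-substituted chromones, as in isoflavone synthesis).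

Step 3
Reactants: 6 3,7,8-trimethoxy-4H-chromen-4-one
Product: 8 2-iodo-3,7,8-trimethoxy-4H-chromen-4-one, via 2-lithio-3,7,8-trimethoxychromone 7 (not isolated)
Conditions: LiN(iPr)2 (1.2 equiv), THF, −78 °C; I2, THF, −78 °C → rt; aqueous Na2S2O3
Reagents that add atoms: iodine, II
Why: C2–H of a 3-substituted chromone is the most acidic site (vinylic, next to the ring oxygen and flanked by the C3 methoxy), so kinetic deprotonation with a hindered lithium amide and iodine quench should give the 2-iodide (C2 lithiation–iodination of chromones).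

Step 4
Reactants: 8 2-iodo-3,7,8-trimethoxy-4H-chromen-4-one; 9 ethynyltrimethylsilane
Product: 10 3,7,8-trimethoxy-2-[(trimethylsilyl)ethynyl]-4H-chromen-4-one
Conditions: PdCl2(PPh3)2 (3 mol %), CuI (5 mol %), Et3N, THF, rt
Reagents that add atoms: none
Why: Sonogashira coupling; the C2–I bond is a vinylogous acyl iodide that should add readily to the zerovalent palladium formed in situ at room temperature, and the tertiary amine base cannot substitute at C2.

Step 5
Reactants: 10 3,7,8-trimethoxy-2-[(trimethylsilyl)ethynyl]-4H-chromen-4-one
Product: 11 2-ethynyl-3,7,8-trimethoxy-4H-chromen-4-one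
Conditions: Bu4NF (1.1 equiv), AcOH (1.2 equiv), THF, −20 → 0 °C
Reagents that add atoms: none
Why: Fluoride-mediated protodesilylation of the alkynylsilane; the AcOH buffer keeps the medium non-basic, so conjugate addition to the activated enyne and opening of the pyrone ring should not compete.

Step 6
Reactants: 12 methyl vinyl ether; 13 chromium hexacarbonyl Cr(CO)6
Product: 16 pentacarbonyl[methoxy(1-methoxyethenyl)carbene]chromium, via 1-methoxyvinyllithium 14 (not isolated), via lithium acylchromate 15 (not isolated)
Conditions: t-BuLi, THF, −78 → 0 °C; Cr(CO)6, THF, 0 °C → rt; evaporate; Me3OBF4, CH2Cl2, 0 °C; rapid filtration through silica under argon, stored cold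
Reagents that add atoms: trimethyloxonium tetrafluoroborate, C[O+](C)C.F[B-](F)(F)F
Why: Fischer carbene synthesis: t-BuLi removes the α-vinylic proton of the enol ether, the vinyllithium adds to a CO ligand of zerovalent Cr(CO)6 to give the acylchromate, and the hard oxonium salt methylates oxygen once THF has been exchanged for CH2Cl2.

Step 7
Reactants: 11 2-ethynyl-3,7,8-trimethoxy-4H-chromen-4-one; 16 pentacarbonyl[methoxy(1-methoxyethenyl)carbene]chromium
Product: 18 2-(2-hydroxy-4,5-dimethoxyphenyl)-3,7,8-trimethoxy-4H-chromen-4-one, via arene–Cr(CO)3 complex 17 (not isolated)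
Conditions: 16 (1.5 equiv), THF (0.05 M), argon, 50 °C; then air, EtOAc, daylight, rt
Reagents that add atoms: none
Why: Thermal loss of one CO from 16 opens a site for alkyne 11, which inserts into the Cr=C bond so that its unsubstituted terminus bonds to the carbene carbon (C5'–C6') and the chromonyl-bearing carbon becomes the new metal-bound carbene centre; CO insertion there (C1'–C2') gives an η4-dienylketene, whose 6π-electrocyclisation joins the ketene carbon to the vinyl CH2 (C2'–C3') and, after tautomerisation of the cyclohexadienone, delivers the 4-methoxyphenol as its Cr(CO)3 complex 17. The closest known reaction type is the Dötz benzannulation of alkenyl(alkoxy)carbene pentacarbonylchromium complexes with terminal alkynes, applied here to an α-methoxyalkenyl complex and a chromonyl alkyne. Ring B is closed as a formal [3+2+1] assembly whose ring-closing event is the thermal disrotatory 6π-electrocyclisation of the dienylketene. No stereocentre is created. The step needs regioselective insertion, secured by the terminal alkyne, whose bulky chromonyl group avoids the methoxy-bearing carbene carbon and so ends up ortho to the new hydroxyl, and it needs phenol rather than cyclopentadiene formation, which an alkenyl complex with an alkoxy donor in a weakly coordinating ether solvent at moderate temperature favours. Air alone should strip the Cr(CO)3 fragment, so the oxidisable 4-methoxyphenol never meets a strong oxidant such as (NH4)2Ce(NO3)6, which would give the quinone.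

Compound list
1 | 1,2,3-trimethoxybenzene | COc1cccc(OC)c1OC | starting material
2 | methoxyacetyl chloride | COCC(=O)Cl | starting material
3 | 2-methoxy-1-(2,3,4-trimethoxyphenyl)ethan-1-one | COCC(=O)c1ccc(OC)c(OC)c1OC | intermediate
4 | 1-(2-hydroxy-3,4-dimethoxyphenyl)-2-methoxyethan-1-one | COCC(=O)c1ccc(OC)c(OC)c1O | intermediate
5 | (Z)-3-(dimethylamino)-1-(2-hydroxy-3,4-dimethoxyphenyl)-2-methoxyprop-2-en-1-one (geometry without consequence) | CN(C)/C=C(\OC)C(=O)c1ccc(OC)c(OC)c1O | intermediate
6 | 3,7,8-trimethoxy-4H-chromen-4-one | COc1coc2c(OC)c(OC)ccc2c1=O | intermediate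
7 | 2-lithio-3,7,8-trimethoxy-4H-chromen-4-one | [Li]c1oc2c(OC)c(OC)ccc2c(=O)c1OC | intermediate
8 | 2-iodo-3,7,8-trimethoxy-4H-chromen-4-one | Ic1oc2c(OC)c(OC)ccc2c(=O)c1OC | intermediate
9 | ethynyltrimethylsilane | C#C[Si](C)(C)C | starting material
10 | 3,7,8-trimethoxy-2-[(trimethylsilyl)ethynyl]-4H-chromen-4-one | C[Si](C)(C)C#Cc1oc2c(OC)c(OC)ccc2c(=O)c1OC | intermediate
11 | 2-ethynyl-3,7,8-trimethoxy-4H-chromen-4-one | C#Cc1oc2c(OC)c(OC)ccc2c(=O)c1OC | intermediate
12 | methyl vinyl ether | COC=C | starting material
13 | chromium hexacarbonyl Cr(CO)6 | [C-]#[O+].[C-]#[O+].[C-]#[O+].[C-]#[O+].[C-]#[O+].[C-]#[O+].[Cr] | starting material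
14 | 1-methoxyvinyllithium | [Li]C(=C)OC | intermediate
15 | lithium pentacarbonyl(2-methoxyprop-2-enoyl)chromate | COC(=C)C([O-])=[Cr].[Li+].[C-]#[O+].[C-]#[O+].[C-]#[O+].[C-]#[O+].[C-]#[O+] | intermediate
16 | pentacarbonyl[methoxy(1-methoxyethenyl)carbene]chromium | COC(=C)C(OC)=[Cr].[C-]#[O+].[C-]#[O+].[C-]#[O+].[C-]#[O+].[C-]#[O+] | intermediate
17 | tricarbonyl{η6-[ring B of 2-(2-hydroxy-4,5-dimethoxyphenyl)-3,7,8-trimethoxy-4H-chromen-4-one]}chromium | COc1cc(O)c(-c2oc3c(OC)c(OC)ccc3c(=O)c2OC)cc1OC.[Cr].[C-]#[O+].[C-]#[O+].[C-]#[O+] | intermediate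
18 | 2-(2-hydroxy-4,5-dimethoxyphenyl)-3,7,8-trimethoxy-4H-chromen-4-one | COc1cc(O)c(-c2oc3c(OC)c(OC)ccc3c(=O)c2OC)cc1OC | target

Total step count: 7. Longest linear sequence: 6 steps (steps 1, 2, 3, 4, 5 and 7); step 6 is a one-step side branch that joins at step 7.

Steps most likely to fail

Step 7. The alkyne may be consumed unproductively: oligomerisation of the electron-poor enyne at the metal, insertion in the reverse sense, cyclisation without CO uptake to a five-membered ring, or thermal decay of the carbene complex before insertion. The fallback gives up the benzannulation for a cross-coupling of known type; it sets out from iodide 8 and comes back at target 18. Commercial 3,4-dimethoxyphenol would be brominated ortho to the hydroxyl (N-bromosuccinimide, MeCN, 0 °C) to 2-bromo-4,5-dimethoxyphenol F1 and benzylated (BnBr, K2CO3, DMF) to 1-(benzyloxy)-2-bromo-4,5-dimethoxybenzene F2. Miyaura borylation (B2pin2, PdCl2(dppf), KOAc, dioxane, 90 °C) would give 2-[2-(benzyloxy)-4,5-dimethoxyphenyl]-4,4,5,5-tetramethyl-1,3,2-dioxaborolane F3. Suzuki–Miyaura coupling of F3 with 8 (Pd(PPh3)4, K3PO4, dioxane with a little water, 80 °C) should give 2-[2-(benzyloxy)-4,5-dimethoxyphenyl]-3,7,8-trimethoxy-4H-chromen-4-one F4, and hydrogenolysis of the benzyl ether (H2, Pd/C, EtOAc, rt) should return 18.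

Step 6. The electron-rich α-methoxyalkenyl carbene complex may degrade during O-methylation with the oxonium salt or on silica (Michael-type oligomerisation, hydrolysis of the carbene carbon), and lithiation of the volatile enol ether may be incomplete. The fallback replaces direct alkylation by the acyloxycarbene exchange; it sets out from acylchromate 15 and comes back at 16. Cation exchange of 15 with Me4NBr in degassed water should precipitate the storable tetramethylammonium pentacarbonyl(2-methoxyprop-2-enoyl)chromate F5, which can be recrystallised instead of chromatographed. Acetyl bromide in CH2Cl2 at −40 °C would convert F5 into pentacarbonyl[acetoxy(1-methoxyethenyl)carbene]chromium F6, and addition of MeOH at −40 → 0 °C should exchange acetoxy for methoxy to give 16, used in step 7 as a filtered solution.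

Step 3. The amide base may add at C2 and open the pyrone ring, the 2-lithio species may attack unreacted chromone, or ring A may be metalated in competition. The fallback installs the C2 carbon during ring construction instead of by deprotonation; it sets out from ketone 4 and comes back at alkyne 11, bypassing 6, 8 and 10. Kostanecki–Robinson acylation (Ac2O, NaOAc, 170 °C) should first give 2,3-dimethoxy-6-(methoxyacetyl)phenyl acetate F7, which in the same flask undergoes intramolecular acyl transfer and cyclodehydration to 3,7,8-trimethoxy-2-methyl-4H-chromen-4-one F8. Oxidation of the activated 2-methyl group (SeO2, xylene, reflux) would give 3,7,8-trimethoxy-4-oxo-4H-chromene-2-carbaldehyde F9, and Ohira–Bestmann homologation (dimethyl (1-diazo-2-oxopropyl)phosphonate, K2CO3, MeOH, 0 °C) should deliver 11.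

Further compounds
F1 | step 7 | 2-bromo-4,5-dimethoxyphenol | COc1cc(O)c(Br)cc1OC
F2 | step 7 | 1-(benzyloxy)-2-bromo-4,5-dimethoxybenzene | COc1cc(Br)c(OCc2ccccc2)cc1OC
F3 | step 7 | 2-[2-(benzyloxy)-4,5-dimethoxyphenyl]-4,4,5,5-tetramethyl-1,3,2-dioxaborolane | COc1cc(B2OC(C)(C)C(C)(C)O2)c(OCc2ccccc2)cc1OC
F4 | step 7 | 2-[2-(benzyloxy)-4,5-dimethoxyphenyl]-3,7,8-trimethoxy-4H-chromen-4-one | COc1cc(OCc2ccccc2)c(-c2oc3c(OC)c(OC)ccc3c(=O)c2OC)cc1OC
F5 | step 6 | tetramethylammonium pentacarbonyl(2-methoxyprop-2-enoyl)chromate | COC(=C)C([O-])=[Cr].C[N+](C)(C)C.[C-]#[O+].[C-]#[O+].[C-]#[O+].[C-]#[O+].[C-]#[O+]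
F6 | step 6 | pentacarbonyl[acetoxy(1-methoxyethenyl)carbene]chromium | COC(=C)C(OC(C)=O)=[Cr].[C-]#[O+].[C-]#[O+].[C-]#[O+].[C-]#[O+].[C-]#[O+]
F7 | step 3 | 2,3-dimethoxy-6-(methoxyacetyl)phenyl acetate | COCC(=O)c1ccc(OC)c(OC)c1OC(C)=O
F8 | step 3 | 3,7,8-trimethoxy-2-methyl-4H-chromen-4-one | Cc1oc2c(OC)c(OC)ccc2c(=O)c1OC
F9 | step 3 | 3,7,8-trimethoxy-4-oxo-4H-chromene-2-carbaldehyde | O=Cc1oc2c(OC)c(OC)ccc2c(=O)c1OC
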